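**Plan**

1. Retrosynthesis: the C15 aldehyde and the C9 angelate are taken back to a 9-keto lactone. The lactone O–C8 bond is then cut to a δ-keto acrylic acid. Its C7–C11 bond and C11=C13 methylene come from a temporary cis-6,12-lactone (tethered Michael addition, then HWE). The C10–vinyl and C5–C4 bonds come from one three-component coupling on a 4-hydroxycyclohexenone, which comes from a p-quinone monoketal.
2. Forward: the carbocycle is the ring of 4-methoxy-3-methylphenol. C5 and C10 are substituted first, the temporary 6,12-lactone ring is closed and opened again, and its carboxyl is finally re-closed on C8 as the trans-8,12-lactone.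
3. Feature that makes the key event possible: the C9 carbonyl (an oxidation level absent from the target) is flanked by quaternary C10, so only C8 can be enolised. The C12 carboxyl on C7 is γ to C8, so a five-membered ring results. C8 stays epimerisable, so the substitution pattern of the six-membered ring dictates the trans fusion.
4. Stereochemistry: C6 by CBS reduction; C5 by delivery from the C6 alkoxide; C10 anti to C5; C7 by the O6 tether; C8 under thermodynamic control; C9 by reagent-controlled reduction.

Key step: step 13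

**Remarks**

- Ring carbons carry their elemane numbers (C5–C10; C1/C2 vinyl, C3/C4/C15 and C11/C12/C13 side chains, C14 methyl). β is the face of the C10 methyl group in the target, α the opposite face.
- Metal salts (alkoxides, enolates, carboxylates) of a numbered compound are not numbered separately.
- Assumption: silyl ether 8 is taken as a catalogue compound (otherwise one silylation of 2-bromoallyl alcohol).

**Route**

Step 1
Reactants: 1 4-methoxy-3-methylphenol
Product: 2 4,4-dimethoxy-3-methylcyclohexa-2,5-dien-1-one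
Conditions: PhI(OAc)2, MeOH, 0 °C
Reagents that add atoms: methanol CO
Why: PhI(OAc)2 oxidation of a p-methoxyphenol in methanol (oxidative dearomatisation) should give the p-quinone monoketal, with the ketal at the future C9 and the free carbonyl at the future C6; no stereocentre is formed.

Step 2
Reactants: 2 4,4-dimethoxy-3-methylcyclohexa-2,5-dien-1-one
Product: 3 4,4-dimethoxy-3-methylcyclohex-2-en-1-one
Conditions: H2 (1 atm), RhCl(PPh3)3 (cat.), benzene, rt
Reagents that add atoms: none
Why: Chemoselective homogeneous (Wilkinson) hydrogenation should reduce the unhindered 1,2-disubstituted C7=C8 and leave the methyl-bearing trisubstituted C5=C10.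

Step 3
Reactants: 3 4,4-dimethoxy-3-methylcyclohex-2-en-1-one
Product: 5 (R)-4-hydroxy-2-methylcyclohex-2-en-1-one, via allylic alcohol ketal 4 (not isolated)
Conditions: (S)-Me-CBS (cat.), catecholborane, toluene, −78 °C; then 1 M HCl, THF, 0 °C
Reagents that add atoms: water O
Why: In the Corey–Bakshi–Shibata reduction the alkenyl side (C5) acts as the large group, so the (S)-catalyst should deliver hydride to the α face and give the (R)-alcohol with C6–OH β (the source of all absolute stereochemistry); mild acid then hydrolyses the ketal to the C9 ketone.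

Step 4
Reactants: 6 (phenylseleno)acetaldehyde diethyl acetal
Product: 7 (phenylseleno)acetaldehyde
Conditions: 1 M HCl, THF, rt
Reagents that add atoms: water O
Why: Acid-catalysed acetal hydrolysis liberates the aldehyde that serves as a vinyl cation equivalent (Clive–Reich selenium method).

Step 5
Reactants: 5 (R)-4-hydroxy-2-methylcyclohex-2-en-1-one; 8 tert-butyl[(2-bromoprop-2-en-1-yl)oxy]dimethylsilane; 7 (phenylseleno)acetaldehyde
Product: 11 5β-[3-(tert-butyldimethylsilyloxy)prop-1-en-2-yl]-6β-hydroxy-10α-[1-hydroxy-2-(phenylseleno)ethyl]-10β-methylcyclohexan-9-one (carbinol epimers), via Grignard reagent 9 (not isolated), via magnesium enolate 10 (not isolated)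
Conditions: 8, Mg, THF; 5, t-BuMgCl (1 equiv), THF, −78 °C, then 9, −78 to −30 °C; then 7, −78 °C; aq NH4Cl
Reagents that add atoms: tert-butyl[(2-bromoprop-2-en-1-yl)oxy]dimethylsilane C=C(Br)CO[Si](C)(C)C(C)(C)C; (phenylseleno)acetaldehyde O=CC[Se]c1ccccc1
Why: In this alkoxide-directed (ligand-assisted) conjugate addition the C6 magnesium alkoxide should deliver the alkenyl group to C5 on its own β face, and aldol addition of the tetrasubstituted enolate 10 to 7 anti to the new C5 substituent sets the quaternary C10 with its methyl β; the carbinol centre is erased in step 6.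

Step 6
Reactants: 11 β-hydroxy selenide from step 5
Product: 14 6β-hydroxy-10β-methyl-5β-[3-(tert-butyldimethylsilyloxy)prop-1-en-2-yl]-10α-vinylcyclohexan-9-one, via bis(trifluoroacetate) 12 (not isolated), via vinyl trifluoroacetate 13 (not isolated)
Conditions: (CF3CO)2O, Et3N, CH2Cl2, 0 °C; then MeOH, NaHCO3, rt
Reagents that add atoms: none
Why: Reductive elimination of a β-hydroxy selenide (Reich–Krief olefination): the trifluoroacetylated carbinol leaves with selenium assistance through a seleniranium ion that loses PhSe+, giving the C10 vinyl group, and methanolysis removes the labile C6 trifluoroacetate.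

Step 7
Reactants: 14 hydroxy vinyl ketone
Product: 17 6β-hydroxy-10β-methyl-5β-[3-(tert-butyldimethylsilyloxy)prop-1-en-2-yl]-10α-vinylcyclohex-7-en-9-one, via bis(silyl) enol ether 15 (not isolated), via silyloxy enone 16 (not isolated)
Conditions: TMSOTf, Et3N, CH2Cl2, 0 °C; Pd(OAc)2, MeCN, rt; K2CO3 (cat.), MeOH, 0 °C
Reagents that add atoms: none
Why: Saegusa–Ito oxidation: the silyl enol ether can form only toward C8 because C10 is quaternary, Pd(II) then gives the C7=C8 enone, and carbonate in methanol cleaves the C6 silyl ether.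

Step 8
Reactants: 17 γ-hydroxy enone; 18 (diethoxyphosphoryl)acetic acid
Product: 19 6β-O-[(diethoxyphosphoryl)acetyl] ester of 17
Conditions: DCC, DMAP (cat.), CH2Cl2, 0 °C to rt
Reagents that add atoms: (diethoxyphosphoryl)acetic acid CCOP(=O)(CC(=O)O)OCC
Why: Steglich esterification of the allylic C6 alcohol installs the phosphonoacetate as a temporary tether on O6.

Step 9
Reactants: 19 phosphonoacetate
Product: 21 9-oxo-11(13)-methylene-cis-6β,12-lactone (C7 side chain β), via phosphono lactone 20 (not isolated)
Conditions: NaH, THF, 0 °C; then (CH2O)n, rt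
Reagents that add atoms: formaldehyde C=O
Why: The intramolecular Michael addition (5-exo-trig) of the phosphonate carbanion can reach C7 only on the face of O6, so the cis-fused γ-lactone sets C7 (all-cis C5/C6/C7); Horner–Wadsworth–Emmons olefination of the phosphono lactone with formaldehyde then gives the exocyclic methylene.

Step 10
Reactants: 21 α-methylene cis-6,12-lactone
Product: 23 allyl 2-[(5β,6β,7β,10β-Me)-6-hydroxy-9-oxo-ring]acrylate (hydroxy allyl ester), via lithium carboxylate 22 (not isolated)
Conditions: LiOH (1.1 equiv), THF/H2O, 0 °C; evaporate; allyl bromide, DMF, rt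
Reagents that add atoms: lithium hydroxide [Li+].[OH-]; allyl bromide C=CCBr
Why: Saponification opens the temporary lactone and SN2 O-alkylation of the carboxylate blocks it, so C6–OH can be acylated without re-lactonisation.

Step 11
Reactants: 23 hydroxy allyl ester
Product: 24 6β-acetoxy allyl ester
Conditions: Ac2O, DMAP, pyridine, rt
Reagents that add atoms: acetic anhydride CC(=O)OC(C)=O
Why: DMAP-catalysed acetylation of the secondary alcohol; Ac2O is far more reactive toward the hydroxyl than the allyl ester, so acetylation should outrun re-lactonisation.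

Step 12
Reactants: 24 acetoxy allyl ester
Product: 25 6β-acetoxy-9-oxo-11(13)-en-12-oic acid (δ-keto acrylic acid)
Conditions: Pd(PPh3)4 (cat.), sodium p-toluenesulfinate, THF/MeOH, rt; dilute acid work-up
Reagents that add atoms: none
Why: Pd(0)-catalysed allyl transfer (Tsuji–Trost deallylation) to the soft sulfinate frees the acid under neutral conditions that leave the acetate and the acrylate untouched.

Step 13
Reactants: 25 δ-keto acrylic acid
Product: 30 6β-acetoxy-9-oxo-11(13)-en-8α,12-lactone (trans-fused), via silyl enol ether 26 (not isolated), via iodo silyl ester 27 (not isolated), via iodo carboxylate 28 (not isolated), via cis-lactone 29 (not isolated)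
Conditions: TMSOTf, Et3N, CH2Cl2, 0 °C; NIS (1.0 equiv), THF, −78 °C; aq NaHCO3, rt; then DBU (0.2 equiv), CH2Cl2, rt
Reagents that add atoms: none
Why: Soft enolisation can occur only toward C8 because C10 is quaternary, so 26 is a single silyl enol ether; NIS iodinates it from the α face (away from the syn-axial C10–Me and C6–OAc) and, once bicarbonate cleaves the silyl ester, the C12 carboxylate displaces the activated α-keto iodide. The closest known reaction type is the intramolecular α-acyloxylation of a ketone through its α-halo derivative (oxidative lactonisation of δ-keto acids to keto-γ-lactones). The γ-lactone closes 5-exo-tet with inversion at C8 and should first give the cis-fused 8β-epimer 29, because backside attack is possible only from the face that carries the C7 side chain. C8 is the only new stereocentre and is set under thermodynamic control: it is α to the C9 ketone, DBU equilibrates it, and only the trans-fused 8α-isomer 30 keeps the C5 and C7 side chains and the lactone oxygen equatorial, whereas 29 must place O8 syn-axial to both C10–Me and C6–OAc. The step needs regioselective functionalisation of C8 (secured by the quaternary C10), chemoselectivity for the enol ether over the three other alkenes (one equivalent of NIS at −78 °C; C6–OH is already acetylated, so no acyl migration to O6), and the trans ring fusion (secured by the epimerisable C8–H).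

Step 14
Reactants: 30 trans keto lactone
Product: 31 6β-acetoxy-9α-hydroxy-11(13)-en-8α,12-lactone
Conditions: (S)-Me-CBS (1 equiv), catecholborane, toluene, −78 to −40 °C
Reagents that add atoms: none
Why: CBS reduction with the quaternary C10 as large group and C8 as small group should deliver hydride to the β face and give the axial 9α-alcohol against the substrate's preference for axial attack; catecholborane at low temperature leaves the α-methylene lactone and the alkenes untouched.

Step 15
Reactants: 31 9α-alcohol; 32 angelic acid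
Product: 34 6β-acetoxy-9α-angeloyloxy-15-(tert-butyldimethylsilyloxy) lactone, via mixed anhydride 33 (not isolated)
Conditions: 32, 2,4,6-trichlorobenzoyl chloride, Et3N, toluene, rt; then 31, 80 °C
Reagents that add atoms: angelic acid OC(=O)/C(C)=C\C
Why: Yamaguchi esterification through the mixed anhydride acylates the hindered alcohol without the nucleophilic catalysis that isomerises angelate to tiglate.

Step 16
Reactants: 34 silyl ether
Product: 35 15-hydroxy compound (allylic alcohol)
Conditions: HF·pyridine, pyridine/THF, 0 °C to rt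
Reagents that add atoms: none
Why: Fluoride cleavage of the primary silyl ether (desilylation) is compatible with the three esters.

Step 17
Reactants: 35 allylic alcohol
Product: 36 target, 6β-acetoxy-9α-angeloyloxy-15-oxoelema-1,3,11(13)-trien-8α,12-olide
Conditions: MnO2, CH2Cl2, rt
Reagents that add atoms: none
Why: MnO2 oxidises only the allylic primary alcohol to the α-substituted acrolein (allylic oxidation), which completes the target.

**Compound list**

In the SMILES of 11, 12, 20, 27 and 28 one centre is left undefined where a mixture is formed or the centre is later erased.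

1 | 4-methoxy-3-methylphenol | Cc1cc(O)ccc1OC | starting material
2 | 4,4-dimethoxy-3-methylcyclohexa-2,5-dien-1-one | O=C1C=CC(OC)(OC)C(C)=C1 | intermediate
3 | 4,4-dimethoxy-3-methylcyclohex-2-en-1-one | O=C1CCC(OC)(OC)C(C)=C1 | intermediate
4 | (R)-4,4-dimethoxy-3-methylcyclohex-2-en-1-ol | COC1(OC)CC[C@@H](O)C=C1C | intermediate
5 | (R)-4-hydroxy-2-methylcyclohex-2-en-1-one | O=C1CC[C@@H](O)C=C1C | intermediate
6 | (phenylseleno)acetaldehyde diethyl acetal | CCOC(C[Se]c1ccccc1)OCC | starting material
7 | (phenylseleno)acetaldehyde | O=CC[Se]c1ccccc1 | intermediate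
8 | tert-butyl[(2-bromoprop-2-en-1-yl)oxy]dimethylsilane | C=C(Br)CO[Si](C)(C)C(C)(C)C | starting material
9 | [3-(tert-butyldimethylsilyloxy)prop-1-en-2-yl]magnesium bromide | C=C([Mg]Br)CO[Si](C)(C)C(C)(C)C | intermediate
10 | magnesium C9-enolate C6-alkoxide after conjugate addition (C5 chain β, C6–O β) | CC1=C(O[Mg]Br)CC[C@@H](O[Mg]Cl)[C@H]1C(=C)CO[Si](C)(C)C(C)(C)C | intermediate
11 | 5β-[3-(TBSO)prop-1-en-2-yl]-6β-hydroxy-10α-[1-hydroxy-2-(phenylseleno)ethyl]-10β-methylcyclohexan-9-one | OC(C[Se]c1ccccc1)[C@]2(C)C(=O)CC[C@@H](O)[C@H]2C(=C)CO[Si](C)(C)C(C)(C)C | intermediate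
12 | bis(trifluoroacetate) of 11 | FC(F)(F)C(=O)OC(C[Se]c1ccccc1)[C@]2(C)C(=O)CC[C@@H](OC(=O)C(F)(F)F)[C@H]2C(=C)CO[Si](C)(C)C(C)(C)C | intermediate
13 | 6β-trifluoroacetoxy-10α-vinyl ketone | C=C[C@]1(C)C(=O)CC[C@@H](OC(=O)C(F)(F)F)[C@H]1C(=C)CO[Si](C)(C)C(C)(C)C | intermediate
14 | 6β-hydroxy-10β-methyl-5β-[3-(TBSO)prop-1-en-2-yl]-10α-vinylcyclohexan-9-one | C=C[C@]1(C)C(=O)CC[C@@H](O)[C@H]1C(=C)CO[Si](C)(C)C(C)(C)C | intermediate
15 | 6β,9-bis(trimethylsilyloxy)-8-ene (silyl enol ether of 14) | C=C[C@]1(C)C(O[Si](C)(C)C)=CC[C@@H](O[Si](C)(C)C)[C@H]1C(=C)CO[Si](C)(C)C(C)(C)C | intermediate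
16 | 6β-trimethylsilyloxy-7-en-9-one | C=C[C@]1(C)C(=O)C=C[C@@H](O[Si](C)(C)C)[C@H]1C(=C)CO[Si](C)(C)C(C)(C)C | intermediate
17 | 6β-hydroxy-7-en-9-one (γ-hydroxy enone) | C=C[C@]1(C)C(=O)C=C[C@@H](O)[C@H]1C(=C)CO[Si](C)(C)C(C)(C)C | intermediate
18 | (diethoxyphosphoryl)acetic acid | CCOP(=O)(CC(=O)O)OCC | starting material
19 | 6β-O-(diethoxyphosphoryl)acetate of 17 | C=C[C@]1(C)C(=O)C=C[C@@H](OC(=O)CP(=O)(OCC)OCC)[C@H]1C(=C)CO[Si](C)(C)C(C)(C)C | intermediate
20 | 11-(diethoxyphosphoryl)-9-oxo-cis-6β,12-lactone | C=C[C@]1(C)C(=O)C[C@H]2C(P(=O)(OCC)OCC)C(=O)O[C@H]2[C@H]1C(=C)CO[Si](C)(C)C(C)(C)C | intermediate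
21 | 9-oxo-11(13)-methylene-cis-6β,12-lactone | C=C[C@]1(C)C(=O)C[C@H]2C(=C)C(=O)O[C@H]2[C@H]1C(=C)CO[Si](C)(C)C(C)(C)C | intermediate
22 | lithium 6β-hydroxy-9-oxo-11(13)-en-12-oate | C=C[C@]1(C)C(=O)C[C@@H](C(=C)C(=O)[O-])[C@@H](O)[C@H]1C(=C)CO[Si](C)(C)C(C)(C)C.[Li+] | intermediate
23 | allyl 6β-hydroxy-9-oxo-11(13)-en-12-oate | C=C[C@]1(C)C(=O)C[C@@H](C(=C)C(=O)OCC=C)[C@@H](O)[C@H]1C(=C)CO[Si](C)(C)C(C)(C)C | intermediate
24 | allyl 6β-acetoxy-9-oxo-11(13)-en-12-oate | C=C[C@]1(C)C(=O)C[C@@H](C(=C)C(=O)OCC=C)[C@@H](OC(C)=O)[C@H]1C(=C)CO[Si](C)(C)C(C)(C)C | intermediate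
25 | 6β-acetoxy-9-oxo-11(13)-en-12-oic acid | C=C[C@]1(C)C(=O)C[C@@H](C(=C)C(=O)O)[C@@H](OC(C)=O)[C@H]1C(=C)CO[Si](C)(C)C(C)(C)C | intermediate
26 | 9-trimethylsilyloxy-8-ene trimethylsilyl ester of 25 | C=C[C@]1(C)C(O[Si](C)(C)C)=C[C@@H](C(=C)C(=O)O[Si](C)(C)C)[C@@H](OC(C)=O)[C@H]1C(=C)CO[Si](C)(C)C(C)(C)C | intermediate
27 | 8-iodo-9-oxo trimethylsilyl ester (8α expected) | C=C[C@]1(C)C(=O)C(I)[C@@H](C(=C)C(=O)O[Si](C)(C)C)[C@@H](OC(C)=O)[C@H]1C(=C)CO[Si](C)(C)C(C)(C)C | intermediate
28 | sodium 8-iodo-9-oxo-12-oate | C=C[C@]1(C)C(=O)C(I)[C@@H](C(=C)C(=O)[O-])[C@@H](OC(C)=O)[C@H]1C(=C)CO[Si](C)(C)C(C)(C)C.[Na+] | intermediate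
29 | 6β-acetoxy-9-oxo-8β,12-lactone (cis-fused 8-epimer) | C=C[C@]1(C)C(=O)[C@H]2OC(=O)C(=C)[C@H]2[C@@H](OC(C)=O)[C@H]1C(=C)CO[Si](C)(C)C(C)(C)C | intermediate
30 | 6β-acetoxy-9-oxo-8α,12-lactone (trans-fused) | C=C[C@]1(C)C(=O)[C@@H]2OC(=O)C(=C)[C@H]2[C@@H](OC(C)=O)[C@H]1C(=C)CO[Si](C)(C)C(C)(C)C | intermediate
31 | 6β-acetoxy-9α-hydroxy-8α,12-lactone | C=C[C@]1(C)[C@H](O)[C@@H]2OC(=O)C(=C)[C@H]2[C@@H](OC(C)=O)[C@H]1C(=C)CO[Si](C)(C)C(C)(C)C | intermediate
32 | angelic acid, (Z)-2-methylbut-2-enoic acid | OC(=O)/C(C)=C\C | starting material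
33 | angelic 2,4,6-trichlorobenzoic anhydride | O=C(OC(=O)/C(C)=C\C)c1c(Cl)cc(Cl)cc1Cl | intermediate
34 | 6β-acetoxy-9α-angeloyloxy-15-O-TBS lactone | C=C[C@]1(C)[C@H](OC(=O)/C(C)=C\C)[C@@H]2OC(=O)C(=C)[C@H]2[C@@H](OC(C)=O)[C@H]1C(=C)CO[Si](C)(C)C(C)(C)C | intermediate
35 | 6β-acetoxy-9α-angeloyloxy-15-hydroxy lactone | C=C[C@]1(C)[C@H](OC(=O)/C(C)=C\C)[C@@H]2OC(=O)C(=C)[C@H]2[C@@H](OC(C)=O)[C@H]1C(=C)CO | intermediate
36 | 6β-acetoxy-9α-angeloyloxy-15-oxoelema-1,3,11(13)-trien-8α,12-olide | C=C[C@]1(C)[C@H](OC(=O)/C(C)=C\C)[C@@H]2OC(=O)C(=C)[C@H]2[C@@H](OC(C)=O)[C@H]1C(=C)C=O | target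

**Totals and risks**

Total step count: 17 (16 in the main line, 1 in a side branch). Longest linear sequence: 16 steps (steps 1–3 and 5–17).

The three steps judged most likely to fail act on the fully substituted, congested ring.

1. Step 13. Loss of HI from the α-iodo ketone to the C7=C8 enone, or intermolecular displacement, may outrun the crowded 5-exo closure, and epimerisation at C8 may stall. The fallback sets out from 25 and returns at 30. The C8 enolate (LiHMDS, THF, −78 °C) would be acylated with 2,2,2-trifluoroethyl trifluoroacetate to the trifluoroacetyl ketone F1. Detrifluoroacetylative diazo transfer (MsN3, Et3N, MeCN) would give the α-diazo ketone acid F2. Rh2(OAc)4 in CH2Cl2 would then close the same O–C8 bond by intramolecular O–H insertion of the carboxylic acid into the rhodium carbenoid. This closure passes through a planar enol, so it is free of the backside-attack geometry; protonation at C8 would give 29 and 30, which DBU converges to 30.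

2. Step 14. Hydride may arrive from the α face (the substrate's preferred axial attack overriding the catalyst), or the hindered ketone may react too slowly. The fallback sets out from 30 and returns at 31. Dimethylamine would add to the α-methylene lactone to give the amine adduct F3. With the Michael acceptor masked, L-Selectride (THF, −78 °C) would attack equatorially under substrate control to give the axial 9α-alcohol F4. Methyl iodide would give the methiodide F5, and aqueous NaHCO3 would eliminate trimethylamine to regenerate the methylene group in 31.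

3. Step 15. Acylation of the axial, neopentyl-type 9α-hydroxyl may fail, and the activated angelate may isomerise from Z to E. The fallback sets out from 31 and returns at 34. The alcohol would be acylated with the small saturated acid 2-[bis(2,2,2-trifluoroethoxy)phosphoryl]propanoic acid (DCC, DMAP) to give the phosphonate ester F6. A Still–Gennari olefination with acetaldehyde (KHMDS, 18-crown-6, THF, −78 °C) would then build the Z-alkene of the angelate on the ring.

**Further compounds**

F1 | step 13 | 8-trifluoroacetyl derivative of keto acid 25 | C=C[C@]1(C)C(=O)C(C(=O)C(F)(F)F)[C@@H](C(=C)C(=O)O)[C@@H](OC(C)=O)[C@H]1C(=C)CO[Si](C)(C)C(C)(C)C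
F2 | step 13 | 8-diazo-9-oxo acid | C=C[C@]1(C)C(=O)C(=[N+]=[N-])[C@@H](C(=C)C(=O)O)[C@@H](OC(C)=O)[C@H]1C(=C)CO[Si](C)(C)C(C)(C)C
F3 | step 14 | 13-(dimethylamino) adduct of keto lactone 30 | C=C[C@]1(C)C(=O)[C@@H]2OC(=O)C(CN(C)C)[C@H]2[C@@H](OC(C)=O)[C@H]1C(=C)CO[Si](C)(C)C(C)(C)C
F4 | step 14 | 13-(dimethylamino)-9α-hydroxy lactone | C=C[C@]1(C)[C@H](O)[C@@H]2OC(=O)C(CN(C)C)[C@H]2[C@@H](OC(C)=O)[C@H]1C(=C)CO[Si](C)(C)C(C)(C)C
F5 | step 14 | 13-(trimethylammonio)-9α-hydroxy lactone iodide | C=C[C@]1(C)[C@H](O)[C@@H]2OC(=O)C(C[N+](C)(C)C)[C@H]2[C@@H](OC(C)=O)[C@H]1C(=C)CO[Si](C)(C)C(C)(C)C.[I-]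
F6 | step 15 | 9α-O-{2-[bis(2,2,2-trifluoroethoxy)phosphoryl]propanoyl} ester of 31 | C=C[C@]1(C)[C@H](OC(=O)C(C)P(=O)(OCC(F)(F)F)OCC(F)(F)F)[C@@H]2OC(=O)C(=C)[C@H]2[C@@H](OC(C)=O)[C@H]1C(=C)CO[Si](C)(C)C(C)(C)C
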